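(The readings were computed from invented constants; the scatter is artificial.)

Follow the starting material, not the target, and count what goes missing on the way.

all flasks: starting material 0.20 M

| run | reagent in the second phase | protic impurity | remark | time | volume of the second phase over the first |
|---|---|---|---|---|---|
| epsilon | 0.24 M | 0.040 M | the very flask that is asked about, followed so far |  |  |
| flask | 0.240 M | 0.0400 M |  | 2.0 h | 0.25 |

- epsilon (time / min: target / %, starting material / %): 8.00: 0.2, 87.7; 15.0: 5.3, 80.7; 25.0: 8.8, 74.2; 30.0: 10.8, 69.2; 40.0: 13.8, 61.6; 50.0: 20.4, 57.6

(readings scatter by 1 percentage point)

* target at 2.0 h, in percent of the starting material charged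
* part of the starting material charged that has reacted at 2.0 h

- in the second phase: reagent in the second phase; everything else is in the first
- charges count per volume of the first phase; a concentration in a rate is the amount of a species over the volume of its own phase; every rate counts per litre of the first phase
- the numbers in the tables scatter with a standard deviation of 1 percentage point
- the earlier runs hold the two phases in the same ratio of volumes as the flask asked about

Over the last 3 readings of this flask, starting material plus target falls short of the charge by 22.2 %. That is close to c(protic impurity)/c(starting material) = 20.0 %, so book the gap as lost to the impurity.

Now treat the reagent as steady, which makes the rate pseudo-first-order: k·c(starting material). The same fraction then goes each minute, and the integral is c(t) = c(t₀)·exp(−k(t−t₀)). The fall from 30.0 min to 50.0 min gives k = 0.00917 min⁻¹, which leaves 30.3 % at 2.0 h.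

The weak link is that this fall may still hold the impurity's share. So reforge k from the target's gain over the same stretch, divided by the mean starting material: the feed constant, the fraction of the starting material turned into target per minute, is 0.00757 min⁻¹, slower. Your reckoning now leaves 33.9 %, so 66.1 % has reacted, and subtracting the gap gives 43.9 % target, counting anything the target has turned into.

The forecast, “I lean towards the lower case”, stands at 42 % target (34 % to 54 %) and 65 % reacted (56 % to 77 %), a little below your figures.

The flask gives 37.0 % target and 64.7 % reacted.

    reagent in the reaction phase ⇌ reagent in the second phase, rate k1*([reagent in the reaction phase] - [reagent in the second phase]/K1) per volume of the first phase (partition coefficient = 0.980, kL = 0.0110 min⁻¹)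
    starting material + reagent in the reaction phase → target (k = 0.0570 M⁻¹ min⁻¹)
    reagent in the reaction phase + target → over-reacted product (k = 0.0240 M⁻¹ min⁻¹)
    starting material + protic impurity → quenched substrate (k = 0.530 M⁻¹ min⁻¹)

Your 0.00757 min⁻¹ left 33.9 % starting material, and this flask holds 35.3 %. The target in this flask stands below your 43.9 %, with 7.71 % over-reacted product beside it, and at 2.00 h target is made 2.27 times faster than it is used up.

In the neighbour read at 3.0 h, 0.00757 min⁻¹ leaves 21.5 % starting material, so 78.5 % has reacted. The computed neighbour gives 74.4 % reacted and 41.3 % target.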